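**Retrosynthetic overview**

1. Atom labels follow the polyketide chain: C1 = lactone carbonyl … C21 = carbinol carbon (methyls on C2, C10, C16, C21). Ring A = C7–C12; ring B = C6, C7, C12–C15.
2. The last bond is C4–C5, made by an intramolecular Claisen condensation that closes the 14-membered ring; the C1–O21 ester is made just before by transesterification.
3. The C17–C20 Z,Z-diene comes from a conjugated diyne by zinc reduction. Rings A and B form together in one intramolecular Diels–Alder reaction (IMDA; bonds C6–C15 and C7–C12) of a linear tetraene ester.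
4. Key bond C15–C16: nickel-catalysed coupling of a dienylzinc (C5–C15) with a propargylic bromide (C16–C21) through a propargylic radical; this step sets C16.
5. Pieces: the bromodiynol from oxidative dimerisation of (R)-but-3-yn-2-ol; the dienyne ester from propyne by syn-diboration and two allyl–alkenyl Suzuki couplings. Ring order: A and B in one step, then the macrocycle.

Assumption: the enol drawn in the target is one tautomer of the C3,C5-dione and C2 is epimerisable, so the route delivers the equilibrated (2S) macrolide in its dione/enol equilibrium form.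

**Route**

Step 1
Reactants: 1 (R)-but-3-yn-2-ol
Product: 2 (2R,7R)-octa-3,5-diyne-2,7-diol
Conditions: CuCl (5 mol%), TMEDA (10 mol%), O2 (1 atm), acetone, 23 °C
Reagents that add atoms: second molecule of (R)-but-3-yn-2-ol C[C@@H](O)C#C
Why: Glaser–Hay oxidative homocoupling joins two molecules of the terminal alkyne 1 at their sp carbons through the copper acetylides, with O2 as terminal oxidant and water as the only by-product; both carbinol centres are untouched, so the diol is C2-symmetric.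

Step 2
Reactants: 2 (2R,7R)-octa-3,5-diyne-2,7-diol
Product: 3 (2R,7S)-7-bromoocta-3,5-diyn-2-ol
Conditions: CBr4 (0.5 equiv), PPh3 (0.55 equiv), CH2Cl2, 0 °C; unreacted 2 recycled
Reagents that add atoms: carbon tetrabromide BrC(Br)(Br)Br
Why: Appel reaction; the two hydroxyls are homotopic, so monobromination gives a single compound, and the (inverted) configuration at the C–Br carbon is erased in step 7.

Step 3
Reactants: 4 (E)-pent-2-en-4-yn-1-ol
Product: 5 (E)-5-bromopent-3-en-1-yne
Conditions: CBr4, PPh3, CH2Cl2, 0 °C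
Reagents that add atoms: carbon tetrabromide BrC(Br)(Br)Br
Why: Appel reaction on the primary allylic alcohol; the E-enyne is retained.

Step 4
Reactants: 6 propyne
Product: 7 2,2'-[(1E)-prop-1-ene-1,2-diyl]bis(4,4,5,5-tetramethyl-1,3,2-dioxaborolane) (the two boryl groups cis)
Conditions: B2pin2, Pt(PPh3)4 (3 mol%), DMF, 80 °C, sealed tube
Reagents that add atoms: bis(pinacolato)diboron CC1(C)OB(OC1(C)C)B1OC(C)(C)C(C)(C)O1
Why: platinum-catalysed syn-diboration (B–B oxidative addition to zerovalent platinum, syn insertion) puts the two boryl groups cis, which later fixes the Z alkene of ring A.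

Step 5
Reactants: 7 cis-1,2-diborylpropene; 8 methyl (2E)-4-bromobut-2-enoate; 5 (E)-5-bromopent-3-en-1-yne
Product: 10 methyl (2E,5Z,8E)-6-methylundeca-2,5,8-trien-10-ynoate, via alkenyl monoboronate 9 (not isolated)
Conditions: Pd(PPh3)4 (5 mol%), CsF (4 equiv), THF, 8 (1.0 equiv), 40 °C; then 5 (1.3 equiv), 65 °C
Reagents that add atoms: none
Why: two Suzuki–Miyaura allyl–alkenyl couplings in one pot; the unhindered terminal C–B bond couples first with 8 and the internal one then with 5, each with retention at the alkenyl carbon and at the linear allyl terminus, giving the 5Z trisubstituted alkene.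

Step 6
Reactants: 11 methyl 3-oxobutanoate
Product: 12 methyl 2-methyl-3-oxobutanoate (racemic)
Conditions: MeI (1.0 equiv), K2CO3, acetone, 56 °C
Reagents that add atoms: iodomethane CI
Why: C-alkylation of the β-keto ester enolate (SN2); one equivalent of MeI limits dialkylation.

Step 7
Reactants: 10 methyl (2E,5Z,8E)-6-methylundeca-2,5,8-trien-10-ynoate; 3 (2R,7S)-7-bromoocta-3,5-diyn-2-ol
Product: 15 methyl (2E,5Z,8E,10E,12R,17R)-17-hydroxy-6,12-dimethyloctadeca-2,5,8,10-tetraene-13,15-diynoate, via alkenylzirconocene chloride 13 (not isolated), via alkenylzinc chloride 14 (not isolated)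
Conditions: 10 (1.4 equiv), Cp2Zr(H)Cl, THF, 0 to 23 °C; ZnCl2, 0 °C; then 3 (1.0 equiv), NiCl2(dme) (10 mol%), (S,S)-iPr-pybox (13 mol%), DME, −20 °C
Reagents that add atoms: none
Why: Proposed new method: nickel/pybox stereoconvergent Negishi alkenylation of a secondary propargylic bromide – bromine abstraction by low-valent nickel gives a planar propargylic radical (so the C–Br configuration of 3 does not matter), the radical is captured by the chiral alkenylnickel species formed from 14, and reductive elimination forges C15–C16 and sets C16 (12R in 15) under ligand control at the diyne-conjugated propargylic carbon; the alkenylzinc chloride tolerates the free hydroxyl; the closest known reactions are the enantioconvergent nickel/pybox Negishi arylation of racemic propargylic bromides and nickel-catalysed enantioconvergent alkenylations of α-bromo carbonyl compounds with alkenylzinc or alkenylzirconium reagents; the (S,S) ligand is named by analogy and its antipode is used if the sense proves opposite.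

Step 8
Reactants: 15 methyl (2E,5Z,8E,10E,12R,17R)-17-hydroxy-6,12-dimethyloctadeca-2,5,8,10-tetraene-13,15-diynoate
Product: 18 methyl (1R,2R,4aR,8aS)-2-[(2R,7R)-7-hydroxyocta-3,5-diyn-2-yl]-6-methyl-1,2,4a,5,8,8a-hexahydronaphthalene-1-carboxylate, via aluminium alkoxide of the tetraene 16 (not isolated), via aluminium alkoxide of the cycloadduct 17 (not isolated)
Conditions: Me2AlCl (2.2 equiv), CH2Cl2, −40 to 0 °C; then 1 M HCl
Reagents that add atoms: none
Why: Lewis-acid-promoted intramolecular Diels–Alder reaction; the endo transition state of the E,E-diene and E-enoate gives the trans-fused ring A/ring B system with the ester cis to the side chain, and the allylic C16 centre (H in the diene plane, dienophile anti to methyl and past the slim diynyl rod) selects the diene face, so C6, C7, C12 and C15 are set together.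

Step 9
Reactants: 18 decalin diynol ester
Product: 19 methyl (1R,2R,4aR,8aS)-2-[(2S,3Z,5Z,7R)-7-hydroxyocta-3,5-dien-2-yl]-6-methyl-1,2,4a,5,8,8a-hexahydronaphthalene-1-carboxylate
Conditions: Zn dust activated with Cu(OAc)2 and AgNO3, MeOH/H2O 1:1, 40 °C
Reagents that add atoms: none
Why: Boland-type reduction of a conjugated diyne by activated zinc gives the Z,Z-diene by cis delivery of hydrogen; the isolated alkenes and the ester are inert.

Step 10
Reactants: 19 Z,Z-dienol ester; 12 methyl 2-methyl-3-oxobutanoate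
Product: 20 methyl (1R,2R,4aR,8aS)-6-methyl-2-[(2S,3Z,5Z,7R)-7-[(2-methyl-3-oxobutanoyl)oxy]octa-3,5-dien-2-yl]-1,2,4a,5,8,8a-hexahydronaphthalene-1-carboxylate (both epimers at the oxobutanoyl C2)
Conditions: 12 (5 equiv), DMAP (0.3 equiv), toluene, 110 °C, 4 Å molecular sieves
Reagents that add atoms: none
Why: DMAP-catalysed transesterification of a β-keto ester (via the acylketene), selective over the hindered decalin ester; acyl–oxygen cleavage leaves C21 untouched.

Step 11
Reactants: 20 keto ester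
Product: 22 target macrolide (2S,6R,7S,12R,15R,16S,21R,17Z,19Z), via dilithium dianion 21 (not isolated)
Conditions: LiN(iPr)2 (3.5 equiv), THF, 0.002 M, −78 to 0 °C; AcOH; then Et3N (0.2 equiv), CH2Cl2, 23 °C
Reagents that add atoms: none
Why: intramolecular Claisen (Dieckmann-type) condensation – the γ-carbanion of the β-keto ester dianion acylates the decalin ester at high dilution to close the 14-membered ring, the dione enolises, and C2 is expected to equilibrate under the amine to the 2S epimer, taken as the more stable one.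

**Compound list**

1 | (R)-but-3-yn-2-ol | C[C@@H](O)C#C | starting material
2 | (2R,7R)-octa-3,5-diyne-2,7-diol | C[C@@H](O)C#CC#C[C@@H](C)O | intermediate
3 | (2R,7S)-7-bromoocta-3,5-diyn-2-ol | C[C@@H](O)C#CC#C[C@H](C)Br | intermediate
4 | (E)-pent-2-en-4-yn-1-ol | OC/C=C/C#C | starting material
5 | (E)-5-bromopent-3-en-1-yne | BrC/C=C/C#C | intermediate
6 | propyne | CC#C | starting material
7 | 2,2'-[(1E)-prop-1-ene-1,2-diyl]bis(4,4,5,5-tetramethyl-1,3,2-dioxaborolane), boryl groups cis | CC1(C)OB(/C(C)=C\B2OC(C)(C)C(C)(C)O2)OC1(C)C | intermediate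
8 | methyl (2E)-4-bromobut-2-enoate | COC(=O)/C=C/CBr | starting material
9 | methyl (2E,5E)-6-(4,4,5,5-tetramethyl-1,3,2-dioxaborolan-2-yl)hepta-2,5-dienoate | COC(=O)/C=C/C/C=C(/C)B1OC(C)(C)C(C)(C)O1 | intermediate
10 | methyl (2E,5Z,8E)-6-methylundeca-2,5,8-trien-10-ynoate | COC(=O)/C=C/C/C=C(/C)C/C=C/C#C | intermediate
11 | methyl 3-oxobutanoate | COC(=O)CC(C)=O | starting material
12 | methyl 2-methyl-3-oxobutanoate (racemic) | COC(=O)C(C)C(C)=O | intermediate
13 | chlorobis(cyclopentadienyl)[(1E,3E,6Z,9E)-11-methoxy-6-methyl-11-oxoundeca-1,3,6,9-tetraen-1-yl]zirconium | COC(=O)/C=C/C/C=C(/C)C/C=C/C=C/[Zr](Cl)(C1C=CC=C1)C1C=CC=C1 | intermediate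
14 | chloro[(1E,3E,6Z,9E)-11-methoxy-6-methyl-11-oxoundeca-1,3,6,9-tetraen-1-yl]zinc | COC(=O)/C=C/C/C=C(/C)C/C=C/C=C/[Zn]Cl | intermediate
15 | methyl (2E,5Z,8E,10E,12R,17R)-17-hydroxy-6,12-dimethyloctadeca-2,5,8,10-tetraene-13,15-diynoate | COC(=O)/C=C/C/C=C(/C)C/C=C/C=C/[C@@H](C)C#CC#C[C@@H](C)O | intermediate
16 | methyl (2E,5Z,8E,10E,12R,17R)-17-{[chloro(methyl)alumanyl]oxy}-6,12-dimethyloctadeca-2,5,8,10-tetraene-13,15-diynoate | COC(=O)/C=C/C/C=C(/C)C/C=C/C=C/[C@@H](C)C#CC#C[C@@H](C)O[Al](C)Cl | intermediate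
17 | methyl (1R,2R,4aR,8aS)-2-[(2R,7R)-7-{[chloro(methyl)alumanyl]oxy}octa-3,5-diyn-2-yl]-6-methyl-1,2,4a,5,8,8a-hexahydronaphthalene-1-carboxylate | CC1=CC[C@@H]2[C@@H](C(=O)OC)[C@@H]([C@@H](C)C#CC#C[C@@H](C)O[Al](C)Cl)C=C[C@H]2C1 | intermediate
18 | methyl (1R,2R,4aR,8aS)-2-[(2R,7R)-7-hydroxyocta-3,5-diyn-2-yl]-6-methyl-1,2,4a,5,8,8a-hexahydronaphthalene-1-carboxylate | CC1=CC[C@@H]2[C@@H](C(=O)OC)[C@@H]([C@@H](C)C#CC#C[C@@H](C)O)C=C[C@H]2C1 | intermediate
19 | methyl (1R,2R,4aR,8aS)-2-[(2S,3Z,5Z,7R)-7-hydroxyocta-3,5-dien-2-yl]-6-methyl-1,2,4a,5,8,8a-hexahydronaphthalene-1-carboxylate | CC1=CC[C@@H]2[C@@H](C(=O)OC)[C@@H]([C@@H](C)/C=C\C=C/[C@@H](C)O)C=C[C@H]2C1 | intermediate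
20 | methyl (1R,2R,4aR,8aS)-6-methyl-2-[(2S,3Z,5Z,7R)-7-[(2-methyl-3-oxobutanoyl)oxy]octa-3,5-dien-2-yl]-1,2,4a,5,8,8a-hexahydronaphthalene-1-carboxylate | CC1=CC[C@@H]2[C@@H](C(=O)OC)[C@@H]([C@@H](C)/C=C\C=C/[C@@H](C)OC(=O)C(C)C(C)=O)C=C[C@H]2C1 | intermediate
21 | dilithium dianion of 20 (ester enolate at C2, carbanion at C4) | CC1=CC[C@@H]2[C@@H](C(=O)OC)[C@@H]([C@@H](C)/C=C\C=C/[C@@H](C)OC(=O)C(C)=C([O-])[CH2-])C=C[C@H]2C1.[Li+].[Li+] | intermediate
22 | target macrolide: 14-membered lactone, C3,C5-dione drawn as the C5 enol, fused to the trans-decalin; (2S,6R,7S,12R,15R,16S,21R), 17Z,19Z | CC1=CC[C@@H]2[C@H]3/C(O)=C\C(=O)[C@H](C)C(=O)O[C@H](C)/C=C\C=C/[C@H](C)[C@H]3C=C[C@H]2C1 | target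

**Step count and risks**

Total steps: 11. Longest linear sequence: 7 steps (4, 5, 7, 8, 9, 10, 11 from propyne; equally 1, 2, 7, 8, 9, 10, 11 from 1).

Most likely to fail, first: step 7. The alkenylzinc may not be accepted in the propargylic coupling, the diyne-delocalised radical may couple at an allenyl position, or ligand control at C16 may be poor. The fallback sets out from 10 and comes back at 15. It makes C15–C16 with a silyl-capped propargylic bromide of the class for which the nickel/pybox coupling is established, and builds the diyne afterwards. Ethynyltrimethylsilane is lithiated (n-BuLi) and added to acetaldehyde to give racemic 4-(trimethylsilyl)but-3-yn-2-ol F1. CBr4/PPh3 turns this into racemic (3-bromobut-1-yn-1-yl)trimethylsilane F2. Coupling of F2 with the alkenylzinc 14 made from 10 under the step 7 catalyst gives methyl (2E,5Z,8E,10E,12R)-6,12-dimethyl-14-(trimethylsilyl)tetradeca-2,5,8,10-tetraen-13-ynoate F3. K2CO3 in MeOH removes silicon to give methyl (2E,5Z,8E,10E,12R)-6,12-dimethyltetradeca-2,5,8,10-tetraen-13-ynoate F4. NBS with AgNO3 converts 1 into (2R)-4-bromobut-3-yn-2-ol F5. Cadiot–Chodkiewicz coupling of F4 with F5 (CuCl, NH2OH·HCl, n-BuNH2, 0 °C) gives 15.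

Second: step 8. Without a directing group on the diene, the facial bias from C16 and the endo preference of an ester dienophile may be modest. The fallback sets out from 15 and comes back at 18. It replaces substrate control by iminium catalysis. i-Bu2AlH reduces 15 to (2E,5Z,8E,10E,12R,17R)-6,12-dimethyloctadeca-2,5,8,10-tetraene-13,15-diyne-1,17-diol F6. TEMPO with PhI(OAc)2 oxidises only the primary allylic alcohol to (2E,5Z,8E,10E,12R,17R)-17-hydroxy-6,12-dimethyloctadeca-2,5,8,10-tetraene-13,15-diynal F7. The trifluoroacetate salt of (2S,5S)-5-benzyl-2-tert-butyl-3-methylimidazolidin-4-one (20 mol%) is the catalyst; by analogy with its known enal Diels–Alder reactions it should expose the enal face needed for 6R,7S. It gives the endo cycloadduct (1R,2R,4aR,8aS)-2-[(2R,7R)-7-hydroxyocta-3,5-diyn-2-yl]-6-methyl-1,2,4a,5,8,8a-hexahydronaphthalene-1-carbaldehyde F8. NaClO2/NaH2PO4 oxidation in the presence of 2-methylbut-2-ene gives (1R,2R,4aR,8aS)-2-[(2R,7R)-7-hydroxyocta-3,5-diyn-2-yl]-6-methyl-1,2,4a,5,8,8a-hexahydronaphthalene-1-carboxylic acid F9, and Me3SiCHN2 gives 18.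

Third: step 11. The hindered methyl ester may be too poor an electrophile for a 14-membered Claisen closure, and the 2S epimer may not be the favoured one on equilibration. The fallback sets out from 19 and comes back at 22. It closes the ring by an aldol addition to an aldehyde instead. i-Bu2AlH reduces 19 to [(1R,2R,4aR,8aS)-2-[(2S,3Z,5Z,7R)-7-hydroxyocta-3,5-dien-2-yl]-6-methyl-1,2,4a,5,8,8a-hexahydronaphthalen-1-yl]methanol F10. TEMPO with PhI(OAc)2 oxidises the primary alcohol to (1R,2R,4aR,8aS)-2-[(2S,3Z,5Z,7R)-7-hydroxyocta-3,5-dien-2-yl]-6-methyl-1,2,4a,5,8,8a-hexahydronaphthalene-1-carbaldehyde F11. Transesterification with 12 (DMAP, toluene, 110 °C) gives (2R,3Z,5Z,7S)-7-[(1R,2R,4aR,8aS)-1-formyl-6-methyl-1,2,4a,5,8,8a-hexahydronaphthalen-2-yl]octa-3,5-dien-2-yl 2-methyl-3-oxobutanoate F12. Its dianion (LiN(iPr)2, 2.2 equiv, high dilution) adds to the aldehyde to give the macrocyclic 5-hydroxy-3-oxo lactone F13 (C5 carbinol epimers). Dess–Martin periodinane, followed by the Et3N equilibration of step 11, then gives 22.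

**Further compounds**

F1 | step 7 | 4-(trimethylsilyl)but-3-yn-2-ol (racemic) | CC(O)C#C[Si](C)(C)C
F2 | step 7 | (3-bromobut-1-yn-1-yl)trimethylsilane (racemic) | CC(Br)C#C[Si](C)(C)C
F3 | step 7 | methyl (2E,5Z,8E,10E,12R)-6,12-dimethyl-14-(trimethylsilyl)tetradeca-2,5,8,10-tetraen-13-ynoate | COC(=O)/C=C/C/C=C(/C)C/C=C/C=C/[C@@H](C)C#C[Si](C)(C)C
F4 | step 7 | methyl (2E,5Z,8E,10E,12R)-6,12-dimethyltetradeca-2,5,8,10-tetraen-13-ynoate | COC(=O)/C=C/C/C=C(/C)C/C=C/C=C/[C@@H](C)C#C
F5 | step 7 | (2R)-4-bromobut-3-yn-2-ol | C[C@@H](O)C#CBr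
F6 | step 8 | (2E,5Z,8E,10E,12R,17R)-6,12-dimethyloctadeca-2,5,8,10-tetraene-13,15-diyne-1,17-diol | OC/C=C/C/C=C(/C)C/C=C/C=C/[C@@H](C)C#CC#C[C@@H](C)O
F7 | step 8 | (2E,5Z,8E,10E,12R,17R)-17-hydroxy-6,12-dimethyloctadeca-2,5,8,10-tetraene-13,15-diynal | O=C/C=C/C/C=C(/C)C/C=C/C=C/[C@@H](C)C#CC#C[C@@H](C)O
F8 | step 8 | (1R,2R,4aR,8aS)-2-[(2R,7R)-7-hydroxyocta-3,5-diyn-2-yl]-6-methyl-1,2,4a,5,8,8a-hexahydronaphthalene-1-carbaldehyde | CC1=CC[C@@H]2[C@@H](C=O)[C@@H]([C@@H](C)C#CC#C[C@@H](C)O)C=C[C@H]2C1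
F9 | step 8 | (1R,2R,4aR,8aS)-2-[(2R,7R)-7-hydroxyocta-3,5-diyn-2-yl]-6-methyl-1,2,4a,5,8,8a-hexahydronaphthalene-1-carboxylic acid | CC1=CC[C@@H]2[C@@H](C(=O)O)[C@@H]([C@@H](C)C#CC#C[C@@H](C)O)C=C[C@H]2C1
F10 | step 11 | [(1R,2R,4aR,8aS)-2-[(2S,3Z,5Z,7R)-7-hydroxyocta-3,5-dien-2-yl]-6-methyl-1,2,4a,5,8,8a-hexahydronaphthalen-1-yl]methanol | CC1=CC[C@@H]2[C@@H](CO)[C@@H]([C@@H](C)/C=C\C=C/[C@@H](C)O)C=C[C@H]2C1
F11 | step 11 | (1R,2R,4aR,8aS)-2-[(2S,3Z,5Z,7R)-7-hydroxyocta-3,5-dien-2-yl]-6-methyl-1,2,4a,5,8,8a-hexahydronaphthalene-1-carbaldehyde | CC1=CC[C@@H]2[C@@H](C=O)[C@@H]([C@@H](C)/C=C\C=C/[C@@H](C)O)C=C[C@H]2C1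
F12 | step 11 | (2R,3Z,5Z,7S)-7-[(1R,2R,4aR,8aS)-1-formyl-6-methyl-1,2,4a,5,8,8a-hexahydronaphthalen-2-yl]octa-3,5-dien-2-yl 2-methyl-3-oxobutanoate | CC1=CC[C@@H]2[C@@H](C=O)[C@@H]([C@@H](C)/C=C\C=C/[C@@H](C)OC(=O)C(C)C(C)=O)C=C[C@H]2C1
F13 | step 11 | macrocyclic 5-hydroxy-3-oxo lactone (target skeleton with sp3 C5 carbinol and C4H2; C2 and C5 epimers) | CC1=CC[C@@H]2[C@H]3C(O)CC(=O)C(C)C(=O)O[C@H](C)/C=C\C=C/[C@H](C)[C@H]3C=C[C@H]2C1
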